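Stevensine 18 ⇒ 17 (acidolysis of N-Boc and N1-PMB) ⇒ α-chloroketone 15 + N-Boc-guanidine 16. The 2-aminoimidazole ring is read as a masked acyl group on C4 and is built last. 15 ⇒ C4 methyl ester 13 (one-carbon homologation with LiCH2Cl).
13 ⇒ monocyclic N-(pivaloyloxy)pyrrole-2-carboxamide 6 + methyl 2-diazobut-3-enoate 10 by a Rh(III)-catalysed C–H activation/[4+3] annulation. C3a–C4 forms at the metal, an allyl shift sets C4=C5, and the N7–C6 bond closes the azepinone ring with loss of the N–OPiv oxidant.
Enabling feature: the lactam carbonyl C8 sits on pyrrole carbon C8a, next to C3a, and C3a is the only pyrrole carbon without bromine. Opened at N7–C6 and C3a–C4, it becomes the lone C3–H of a 4,5-dibromopyrrole-2-carboxamide, ortho to a directing amide nitrogen. The C4=C5–C6 segment of the seven-membered ring maps onto a vinylcarbene (C4 = carbene carbon, C6 = vinyl terminus).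
Order of rings: pyrrole (bought, both Br in place) → seven-membered lactam (step 7) → 2-aminoimidazole (step 9). 6 comes from ester 1 in three steps and 10 from methyl acetoacetate 7 in three steps.
Key step: step 7

Remark on the chemistry: stevensine has no stereocentre and its only C=C lies inside the seven-membered ring. The given SMILES therefore describes one achiral compound and no enantioselective step is needed.

Step 1
Reactants: 1 methyl 4,5-dibromo-1H-pyrrole-2-carboxylate
Product: 2 methyl 4,5-dibromo-1-(4-methoxybenzyl)-1H-pyrrole-2-carboxylate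
Conditions: PMBCl (1.2 equiv), K2CO3, DMF, rt
Reagents that add atoms: 4-methoxybenzyl chloride, COc1ccc(CCl)cc1
Why: SN2 N-alkylation of the acidic pyrrole N–H installs an acid-labile group that blocks N1, which would otherwise form an N,N-chelate with rhodium in step 7.

Step 2
Reactants: 2 methyl 4,5-dibromo-1-(4-methoxybenzyl)-1H-pyrrole-2-carboxylate
Product: 3 4,5-dibromo-1-(4-methoxybenzyl)-1H-pyrrole-2-carboxylic acid
Conditions: LiOH, THF/MeOH/H2O, 50 °C; then 1 M HCl
Reagents that add atoms: lithium hydroxide, [Li+].[OH-]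
Why: Ester saponification, to which the aryl bromides and the PMB group are inert.

Step 3
Reactants: 3 4,5-dibromo-1-(4-methoxybenzyl)-1H-pyrrole-2-carboxylic acid; 4 O-pivaloylhydroxylammonium trifluoromethanesulfonate
Product: 6 4,5-dibromo-1-(4-methoxybenzyl)-N-(pivaloyloxy)-1H-pyrrole-2-carboxamide, via 4,5-dibromo-1-(4-methoxybenzyl)-1H-pyrrole-2-carbonyl chloride 5 (not isolated)
Conditions: (COCl)2, cat. DMF, CH2Cl2, 0 °C→rt, evaporate; then 4, K2CO3, EtOAc/H2O, 0 °C→rt
Reagents that add atoms: none
Why: Acid chloride formation followed by Schotten–Baumann N-acylation of the O-acylhydroxylamine is the standard access to N-(pivaloyloxy)amides, and it brings in N7 of the target together with its directing and oxidising group.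

Step 4
Reactants: 7 methyl acetoacetate
Product: 8 methyl 2-diazo-3-oxobutanoate
Conditions: p-ABSA, Et3N, MeCN, 0 °C→rt
Reagents that add atoms: 4-acetamidobenzenesulfonyl azide, CC(=O)Nc1ccc(cc1)S(=O)(=O)N=[N+]=[N-]
Why: Regitz diazo transfer to an active methylene compound.

Step 5
Reactants: 8 methyl 2-diazo-3-oxobutanoate
Product: 9 methyl 2-diazo-3-hydroxybutanoate (racemic)
Conditions: NaBH4, MeOH, 0 °C
Reagents that add atoms: none
Why: Chemoselective borohydride reduction of the ketone beside the diazo ester, in which the new carbinol stereocentre forms as a racemate and is erased again in step 6.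

Step 6
Reactants: 9 methyl 2-diazo-3-hydroxybutanoate (racemic)
Product: 10 methyl 2-diazobut-3-enoate
Conditions: POCl3, Et3N, CH2Cl2, 0 °C; product kept cold and used at once
Reagents that add atoms: none
Why: Alcohol dehydration (dichlorophosphate formation and E2 elimination towards the methyl group) is the established access to this vinyldiazoacetate, which is used at once because vinyl diazo compounds slowly undergo 1,5-electrocyclisation.

Step 7
Reactants: 6 4,5-dibromo-1-(4-methoxybenzyl)-N-(pivaloyloxy)-1H-pyrrole-2-carboxamide; 10 methyl 2-diazobut-3-enoate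
Product: 13 methyl 2,3-dibromo-1-(4-methoxybenzyl)-8-oxo-1,6,7,8-tetrahydropyrrolo[2,3-c]azepine-4-carboxylate, via five-membered Cp*Rh(III) rhodacycle (Rh on amide N and pyrrole C3) 11 (not isolated), via eight-membered σ-allyl Cp*Rh(III) rhodacycle (Rh on amide N and the terminal CH2) 12 (not isolated)
Conditions: [Cp*RhCl2]2 (2.5 mol %), CsOAc (30 mol %), MeCN, rt, N2; 10 (1.5 equiv) added slowly as a cold solution
Reagents that add atoms: none
Why: Cp*Rh(OAc)2, formed in the flask, binds the deprotonated amide nitrogen of 6 and cleaves the only ortho C–H (pyrrole C3) by acetate-assisted concerted metalation–deprotonation to give 11, which takes up 10, loses N2 and forms C3a–C4 by 1,1-migratory insertion of the pyrrolyl group into the rhodium carbene. The crowded tertiary alkyl-rhodium then slips by an η1–η3–η1 allyl shift to the unsubstituted CH2 terminus (12), which sets C4=C5, and C–N reductive elimination coupled to cleavage of the N–O bond (internal oxidant) forms N7–C6, after which protonolysis frees the N–H lactam 13, pivalic acid and Rh(III). The closest known reaction type is the Rh(III)-catalysed C–H activation/[4+3] annulation of N-(pivaloyloxy)benzamides with vinyldiazoacetates to 2-benzazepin-1-ones, applied here to a pyrrole-2-carboxamide. The one ring that closes is the seven-membered lactam, by inner-sphere C(sp3)–N reductive elimination that contracts the eight-membered metallacycle 12, that is, nitrogen joins the CH2 end of an allyl unit whose double bond stays inside the new ring and is therefore cis. No stereocentre is formed. The step needs site selectivity (secured because C4 and C5 of 6 carry bromine and N1 carries the PMB group, so neither a second C–H nor an N,N-chelate is available), [4+3] over [4+1] closure (secured by the primary versus the fully substituted allyl terminus, the latter wedged against the neighbouring bromine, and by conjugation of the new alkene with ester and pyrrole) and C–H over C–Br activation (Rh(III) at room temperature does not add oxidatively to aryl bromides).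

Step 8
Reactants: 13 methyl 2,3-dibromo-1-(4-methoxybenzyl)-8-oxo-1,6,7,8-tetrahydropyrrolo[2,3-c]azepine-4-carboxylate
Product: 15 2,3-dibromo-4-(2-chloroacetyl)-1-(4-methoxybenzyl)-6,7-dihydropyrrolo[2,3-c]azepin-8(1H)-one, via dilithium hemiketal adduct (N7-lithiated lactam, C(OLi)(OMe)(CH2Cl) on C4, racemic) 14 (not isolated)
Conditions: LiHMDS (1.05 equiv), THF, −78 °C; ICH2Cl (3 equiv), then MeLi·LiBr (2.8 equiv) dropwise, −78 °C; AcOH/THF quench at −78 °C
Reagents that add atoms: chloroiodomethane, ClCI
Why: Homologation of an ester to an α-chloroketone with a lithium carbenoid (nucleophilic acyl substitution) should work because I/Li exchange on ICH2Cl outruns Br/Li exchange, the lithiated lactam is self-protected, and adduct 14 persists at −78 °C until the acidic quench, which prevents a second addition.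

Step 9
Reactants: 15 2,3-dibromo-4-(2-chloroacetyl)-1-(4-methoxybenzyl)-6,7-dihydropyrrolo[2,3-c]azepin-8(1H)-one; 16 N-Boc-guanidine
Product: 17 tert-butyl 2-amino-4-[2,3-dibromo-1-(4-methoxybenzyl)-8-oxo-1,6,7,8-tetrahydropyrrolo[2,3-c]azepin-4-yl]-1H-imidazole-1-carboxylate
Conditions: 16 (3 equiv), NaI (20 mol %), DMF, rt
Reagents that add atoms: none
Why: Imidazole synthesis from an α-haloketone and N-Boc-guanidine (Finkelstein-assisted N-alkylation, cyclisation onto the ketone, dehydration) gives the 1-Boc-2-aminoimidazole directly, and the five-membered ring closure should outrun conjugate addition to the enone.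

Step 10
Reactants: 17 tert-butyl 2-amino-4-[2,3-dibromo-1-(4-methoxybenzyl)-8-oxo-1,6,7,8-tetrahydropyrrolo[2,3-c]azepin-4-yl]-1H-imidazole-1-carboxylate
Product: 18 stevensine, 4-(2-amino-1H-imidazol-4-yl)-2,3-dibromo-6,7-dihydropyrrolo[2,3-c]azepin-8(1H)-one
Conditions: TFA, anisole (10 equiv), 60 °C; evaporate; NH3/MeOH (free base)
Reagents that add atoms: none
Why: SN1 acidolysis cleaves the Boc carbamate and the N-(4-methoxybenzyl) bond to the electron-poor pyrrole, anisole traps the benzyl cation by Friedel–Crafts alkylation, and the protonated 2-aminoimidazole, the lactam and the bromides should tolerate the acid.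

Compound list
1 | methyl 4,5-dibromo-1H-pyrrole-2-carboxylate | COC(=O)c1cc(Br)c(Br)[nH]1 | starting material
2 | methyl 4,5-dibromo-1-(4-methoxybenzyl)-1H-pyrrole-2-carboxylate | COC(=O)c1cc(Br)c(Br)n1Cc1ccc(OC)cc1 | intermediate
3 | 4,5-dibromo-1-(4-methoxybenzyl)-1H-pyrrole-2-carboxylic acid | OC(=O)c1cc(Br)c(Br)n1Cc1ccc(OC)cc1 | intermediate
4 | O-pivaloylhydroxylammonium trifluoromethanesulfonate | CC(C)(C)C(=O)O[NH3+].[O-]S(=O)(=O)C(F)(F)F | starting material
5 | 4,5-dibromo-1-(4-methoxybenzyl)-1H-pyrrole-2-carbonyl chloride | ClC(=O)c1cc(Br)c(Br)n1Cc1ccc(OC)cc1 | intermediate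
6 | 4,5-dibromo-1-(4-methoxybenzyl)-N-(pivaloyloxy)-1H-pyrrole-2-carboxamide | CC(C)(C)C(=O)ONC(=O)c1cc(Br)c(Br)n1Cc1ccc(OC)cc1 | intermediate
7 | methyl acetoacetate | COC(=O)CC(C)=O | starting material
8 | methyl 2-diazo-3-oxobutanoate | COC(=O)C(=[N+]=[N-])C(C)=O | intermediate
9 | methyl 2-diazo-3-hydroxybutanoate (racemic) | COC(=O)C(=[N+]=[N-])C(C)O | intermediate
10 | methyl 2-diazobut-3-enoate | COC(=O)C(=[N+]=[N-])C=C | intermediate
11 | five-membered Cp*Rh(III) rhodacycle of 6 (Rh on amide N and pyrrole C3; Cp* written as its anion) | C[c-]1c(C)c(C)c(C)c1C.CC(C)(C)C(=O)ON1[Rh+]c2c(Br)c(Br)n(Cc3ccc(OC)cc3)c2C1=O | intermediate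
12 | eight-membered σ-allyl Cp*Rh(III) rhodacycle (Rh on amide N and terminal CH2; Cp* written as its anion) | C[c-]1c(C)c(C)c(C)c1C.COC(=O)C1=CC[Rh+]N(OC(=O)C(C)(C)C)C(=O)c2n(Cc3ccc(OC)cc3)c(Br)c(Br)c21 | intermediate
13 | methyl 2,3-dibromo-1-(4-methoxybenzyl)-8-oxo-1,6,7,8-tetrahydropyrrolo[2,3-c]azepine-4-carboxylate | COC(=O)C1=CCNC(=O)c2n(Cc3ccc(OC)cc3)c(Br)c(Br)c21 | intermediate
14 | dilithium hemiketal adduct of 13 with chloromethyllithium (racemic) | [Li+].[Li+].COC([O-])(CCl)C1=CC[N-]C(=O)c2n(Cc3ccc(OC)cc3)c(Br)c(Br)c21 | intermediate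
15 | 2,3-dibromo-4-(2-chloroacetyl)-1-(4-methoxybenzyl)-6,7-dihydropyrrolo[2,3-c]azepin-8(1H)-one | O=C(CCl)C1=CCNC(=O)c2n(Cc3ccc(OC)cc3)c(Br)c(Br)c21 | intermediate
16 | N-Boc-guanidine | CC(C)(C)OC(=O)NC(N)=N | starting material
17 | tert-butyl 2-amino-4-[2,3-dibromo-1-(4-methoxybenzyl)-8-oxo-1,6,7,8-tetrahydropyrrolo[2,3-c]azepin-4-yl]-1H-imidazole-1-carboxylate | CC(C)(C)OC(=O)n1cc(nc1N)C1=CCNC(=O)c2n(Cc3ccc(OC)cc3)c(Br)c(Br)c21 | intermediate
18 | stevensine | Nc1ncc(C2=CCNC(=O)c3[nH]c(Br)c(Br)c32)[nH]1 | target

Total step count: 10. Longest linear sequence: 7 (steps 1–3 or 4–6, then 7–10).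

Steps most likely to fail

Step 7. Rhodation and carbene insertion take place right beside a bromine and may be slow, so that 10 is lost by 1,5-electrocyclisation before it is captured. The allyl-rhodium stage may also close at the fully substituted carbon or be protonated off the metal. The fallback uses no C–H activation and no diazo compound, and it closes the same N7–C6 bond by SN2. It sets out from 2.
- Directed magnesiation of the only ring C–H with TMPMgCl·LiCl (THF, −25 °C) and copper-mediated acylation with methyl chlorooxoacetate should give the α-keto ester methyl 4,5-dibromo-3-(2-methoxy-2-oxoacetyl)-1-(4-methoxybenzyl)-1H-pyrrole-2-carboxylate F1.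
- Vinylmagnesium bromide (THF, −78 °C) adds to the ketone and the alkoxide closes on the neighbouring ester. This should give the racemic vinyl lactone methyl 2,3-dibromo-4-ethenyl-1-(4-methoxybenzyl)-6-oxo-4,6-dihydro-1H-furo[3,4-b]pyrrole-4-carboxylate F2.
- NH3 in MeOH should open the strained lactone, in preference to the hindered ester, to the racemic hydroxy amide methyl 2-[4,5-dibromo-2-carbamoyl-1-(4-methoxybenzyl)-1H-pyrrol-3-yl]-2-hydroxybut-3-enoate F3.
- PBr3 (0 °C) converts the tertiary allylic alcohol with allylic transposition (SN2′) into the primary allylic bromide methyl (E)-4-bromo-2-[4,5-dibromo-2-carbamoyl-1-(4-methoxybenzyl)-1H-pyrrol-3-yl]but-2-enoate F4. The other alkene isomer can equilibrate by bromide exchange.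
- Cs2CO3 in dilute DMF closes the ring by N-allylation of the primary amide, which comes back to the route at 13.

Step 8. Bromine–lithium exchange at the pyrrole, deprotonation at C6, or early collapse of 14 followed by a second addition may erode the homologation. The fallback uses no organolithium and goes through a diazoketone. It sets out from 13.
- LiOH (THF/H2O) should give 2,3-dibromo-1-(4-methoxybenzyl)-8-oxo-1,6,7,8-tetrahydropyrrolo[2,3-c]azepine-4-carboxylic acid F5.
- Isobutyl chloroformate/N-methylmorpholine (THF, −15 °C) gives its isobutyl carbonic mixed anhydride F6.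
- Ethereal diazomethane gives 2,3-dibromo-4-(2-diazoacetyl)-1-(4-methoxybenzyl)-6,7-dihydropyrrolo[2,3-c]azepin-8(1H)-one F7.
- HCl in dioxane (0 °C, Nierenstein-type hydrochlorination) then rejoins the route at 15.

Step 10. The N1–benzyl bond may ionise too slowly. The forcing acid then needed invites protodebromination at C2 and re-alkylation of the product by the benzyl cation. The fallback debenzylates oxidatively instead of by acidolysis, and does so before the oxidation-sensitive 2-aminoimidazole exists. It sets out from 15.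
- CAN (MeCN/H2O, 0 °C) should give 2,3-dibromo-4-(2-chloroacetyl)-6,7-dihydropyrrolo[2,3-c]azepin-8(1H)-one F8.
- Condensation with 16 as in step 9 gives tert-butyl 2-amino-4-(2,3-dibromo-8-oxo-1,6,7,8-tetrahydropyrrolo[2,3-c]azepin-4-yl)-1H-imidazole-1-carboxylate F9.
- TFA/CH2Cl2 at rt then has to remove only the Boc group and comes back to the route at 18.

Further compounds
F1 | step 7 | methyl 4,5-dibromo-3-(2-methoxy-2-oxoacetyl)-1-(4-methoxybenzyl)-1H-pyrrole-2-carboxylate | COC(=O)C(=O)c1c(Br)c(Br)n(Cc2ccc(OC)cc2)c1C(=O)OC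
F2 | step 7 | methyl 2,3-dibromo-4-ethenyl-1-(4-methoxybenzyl)-6-oxo-4,6-dihydro-1H-furo[3,4-b]pyrrole-4-carboxylate (racemic) | COC(=O)C1(C=C)OC(=O)c2n(Cc3ccc(OC)cc3)c(Br)c(Br)c21
F3 | step 7 | methyl 2-[4,5-dibromo-2-carbamoyl-1-(4-methoxybenzyl)-1H-pyrrol-3-yl]-2-hydroxybut-3-enoate (racemic) | COC(=O)C(O)(C=C)c1c(Br)c(Br)n(Cc2ccc(OC)cc2)c1C(N)=O
F4 | step 7 | methyl (E)-4-bromo-2-[4,5-dibromo-2-carbamoyl-1-(4-methoxybenzyl)-1H-pyrrol-3-yl]but-2-enoate | COC(=O)/C(=C/CBr)c1c(Br)c(Br)n(Cc2ccc(OC)cc2)c1C(N)=O
F5 | step 8 | 2,3-dibromo-1-(4-methoxybenzyl)-8-oxo-1,6,7,8-tetrahydropyrrolo[2,3-c]azepine-4-carboxylic acid | OC(=O)C1=CCNC(=O)c2n(Cc3ccc(OC)cc3)c(Br)c(Br)c21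
F6 | step 8 | isobutyl carbonic mixed anhydride of F5 | CC(C)COC(=O)OC(=O)C1=CCNC(=O)c2n(Cc3ccc(OC)cc3)c(Br)c(Br)c21
F7 | step 8 | 2,3-dibromo-4-(2-diazoacetyl)-1-(4-methoxybenzyl)-6,7-dihydropyrrolo[2,3-c]azepin-8(1H)-one | [N-]=[N+]=CC(=O)C1=CCNC(=O)c2n(Cc3ccc(OC)cc3)c(Br)c(Br)c21
F8 | step 10 | 2,3-dibromo-4-(2-chloroacetyl)-6,7-dihydropyrrolo[2,3-c]azepin-8(1H)-one | O=C(CCl)C1=CCNC(=O)c2[nH]c(Br)c(Br)c21
F9 | step 10 | tert-butyl 2-amino-4-(2,3-dibromo-8-oxo-1,6,7,8-tetrahydropyrrolo[2,3-c]azepin-4-yl)-1H-imidazole-1-carboxylate | CC(C)(C)OC(=O)n1cc(nc1N)C1=CCNC(=O)c2[nH]c(Br)c(Br)c21
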